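**Retrosynthetic overview**
1. Kurarinone ⇐ its tris-MOM ether by acetal methanolysis; the MOM groups are the only protecting groups of the route.
2. Tris-MOM flavanone ⇐ a B-ring-free 6b-hydroxy-cyclopropa[b]benzofuran plus 1-bromo-2,4-bis(methoxymethoxy)benzene. One radical operation expands the five-membered furan ring to the pyranone, attaches the B ring at C2 and sets C2 as (S).
3. Enabling feature: the ring-fusion bond C1a–C6b shared by the cyclopropane and the furan ring (a 2-oxabicyclo[3.1.0]hexane unit). C6b carries the OH and becomes C4=O, C1a carries the ring oxygen and becomes the oxygen-stabilised C2 radical, and the cyclopropane CH2 becomes C3.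
4. Cyclopropanol ⇐ benzofuran-3(2H)-one (enolate cyclopropanation) ⇐ α-chloroketone ⇐ 2-lavandulyl-5-methoxy-1,3-bis(methoxymethoxy)benzene, made by two directed ortho-metalations of 3,5-bis(methoxymethoxy)anisole; the side-chain centre comes from an Evans deconjugative alkylation.
5. Ring order: A and B rings are bought as arenes; furanone ring (five-membered) → cyclopropane → pyranone ring (six-membered) by one-carbon ring expansion.

Key step: step 11

Remark on the chemistry: the side-chain centre is (R) in the target but (S) in the acyl oxazolidinone, lavandulol and its iodide, only because C=O, CH2OH and CH2I outrank isopropenyl while CH2–aryl does not; the spatial arrangement is the same throughout. The antipode of the chiral ligand in step 11 is assumed to be fixed by a screen so that the 2S product is favoured. "Lavandulyl" below means (2R)-5-methyl-2-(prop-1-en-2-yl)hex-4-en-1-yl.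

**Route**

Step 1
Reactants: 1 (S)-4-benzyl-1,3-oxazolidin-2-one; 2 3-methylbut-2-enoyl chloride
Product: 3 (S)-4-benzyl-3-(3-methylbut-2-enoyl)-1,3-oxazolidin-2-one
Conditions: n-BuLi, THF, −78 °C; then 2, −78 → 0 °C
Reagents that add atoms: none
Why: N-acylation of the lithiated oxazolidinone (loading of the Evans auxiliary) is fast at −78 °C and creates no stereocentre.

Step 2
Reactants: 3 (S)-4-benzyl-3-(3-methylbut-2-enoyl)-1,3-oxazolidin-2-one; 4 1-bromo-3-methylbut-2-ene (prenyl bromide)
Product: 6 (S)-4-benzyl-3-[(2S)-5-methyl-2-(prop-1-en-2-yl)hex-4-enoyl]-1,3-oxazolidin-2-one, via sodium (Z)-dienolate 5 (not isolated)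
Conditions: NaHMDS, THF, −78 °C; then 4, −78 → −40 °C
Reagents that add atoms: none
Why: Evans alkylation in its deconjugative form: γ-deprotonation of the s-cis enoyl imide gives the chelated (Z)-dienolate, which is alkylated at the α-carbon on the face opposite the C4 benzyl group, so the new centre should be (2S) and the isopropenyl group is unveiled in the same event.

Step 3
Reactants: 6 (S)-4-benzyl-3-[(2S)-5-methyl-2-(prop-1-en-2-yl)hex-4-enoyl]-1,3-oxazolidin-2-one
Product: 7 (2S)-5-methyl-2-(prop-1-en-2-yl)hex-4-en-1-ol [(S)-lavandulol]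
Conditions: LiBH4, MeOH (1 equiv), Et2O, 0 °C
Reagents that add atoms: none
Why: Reductive removal of the Evans auxiliary with lithium borohydride gives the primary alcohol under non-enolising conditions, so the α-centre (allylic and α to the carbonyl) keeps its configuration and the alkene does not move into conjugation.

Step 4
Reactants: 7 (S)-lavandulol
Product: 8 (2S)-1-iodo-5-methyl-2-(prop-1-en-2-yl)hex-4-ene [(S)-lavandulyl iodide]
Conditions: PPh3, imidazole, I2 (premixed), CH2Cl2, 0 °C → rt
Reagents that add atoms: iodine, II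
Why: The Appel reaction substitutes only at the primary CH2 by SN2, so the adjacent stereocentre is untouched, and premixing PPh3 with I2 keeps free iodine away from the alkenes.

Step 5
Reactants: 9 5-methoxybenzene-1,3-diol
Product: 10 1-methoxy-3,5-bis(methoxymethoxy)benzene
Conditions: MOMCl, i-Pr2NEt, CH2Cl2, 0 °C → rt
Reagents that add atoms: chloromethyl methyl ether, COCCl
Why: Williamson-type O-alkylation of both phenols installs the acetals that direct both metalations and later become the ring oxygen and the 7-OH.

Step 6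
Reactants: 10 1-methoxy-3,5-bis(methoxymethoxy)benzene; 8 (S)-lavandulyl iodide
Product: 12 2-lavandulyl-5-methoxy-1,3-bis(methoxymethoxy)benzene, via aryllithium 11 (not isolated)
Conditions: n-BuLi, THF, 0 °C; then 8, DMPU, −78 °C → rt
Reagents that add atoms: none
Why: Directed ortho-metalation should take the carbon flanked by both OMOM groups (cooperative direction, stronger than OMOM/OMe), and the aryllithium is alkylated by the primary iodide in an SN2 reaction that does not touch the stereocentre.

Step 7
Reactants: 12 2-lavandulyl-5-methoxy-1,3-bis(methoxymethoxy)benzene; 13 2-chloro-N-methoxy-N-methylacetamide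
Product: 15 2-chloro-1-[3-lavandulyl-6-methoxy-2,4-bis(methoxymethoxy)phenyl]ethan-1-one, via aryllithium 14 (not isolated)
Conditions: n-BuLi, THF, −78 → 0 °C; then 13, −78 °C
Reagents that add atoms: none
Why: The second directed ortho-metalation can only take one of the two equivalent ring positions between OMOM and OMe, and the Weinreb ketone synthesis stops at the α-chloroketone because the chelated tetrahedral adduct persists until work-up.

Step 8
Reactants: 15 2-chloro-1-[3-lavandulyl-6-methoxy-2,4-bis(methoxymethoxy)phenyl]ethan-1-one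
Product: 17 7-lavandulyl-4-methoxy-6-(methoxymethoxy)-1-benzofuran-3(2H)-one, via ortho-hydroxy α-chloroketone 16 (not isolated)
Conditions: MgBr2·OEt2, CH2Cl2, 0 °C → rt; aqueous work-up; then K2CO3, acetone, rt
Reagents that add atoms: none
Why: Magnesium bromide chelated between the ketone and the ortho acetal oxygen should cleave only that MOM ether (the para one and the methyl ether stay), and the freed phenol closes the five-membered ring by intramolecular Williamson etherification (5-exo-tet) on the α-chloroketone.

Step 9
Reactants: 17 7-lavandulyl-4-methoxy-6-(methoxymethoxy)-1-benzofuran-3(2H)-one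
Product: 19 3-lavandulyl-6-methoxy-4-(methoxymethoxy)-1,1a-dihydro-6bH-cyclopropa[b][1]benzofuran-6b-ol (cis-fused; both ring-fusion diastereomers), via lithium benzofuran-3-olate 18 (not isolated)
Conditions: LiHMDS, THF, −78 °C; then CH2I2, SmI2, THF, −78 °C → rt
Reagents that add atoms: diiodomethane, ICI
Why: Cyclopropanation of a lithium enolate by the samarium carbenoid from CH2I2/SmI2 is oxygen-directed and ignores isolated alkenes, so only the enolate C2=C3 bond should react; the fusion is necessarily cis, and the two diastereomers need no separation because both new centres vanish in step 11.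

Step 10
Reactants: 20 4-bromobenzene-1,3-diol
Product: 21 1-bromo-2,4-bis(methoxymethoxy)benzene
Conditions: MOMCl, i-Pr2NEt, CH2Cl2, 0 °C → rt
Reagents that add atoms: chloromethyl methyl ether, COCCl
Why: The same Williamson-type acetal protection gives a B-ring bromide whose MOM ethers tolerate the nickel/photoredox step and leave together with the A-ring MOM group at the end.

Step 11
Reactants: 19 3-lavandulyl-6-methoxy-4-(methoxymethoxy)-1,1a-dihydro-6bH-cyclopropa[b][1]benzofuran-6b-ol; 21 1-bromo-2,4-bis(methoxymethoxy)benzene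
Product: 23 (2S)-2-[2,4-bis(methoxymethoxy)phenyl]-8-lavandulyl-5-methoxy-7-(methoxymethoxy)-2,3-dihydro-4H-chromen-4-one, via 4-oxochroman-2-yl radical 22 (not isolated)
Conditions: NiBr2·DME (10 mol %), chiral bis(imidazoline) ligand L* (12 mol %), 4CzIPN (2 mol %), 2,4,6-collidine, DMA, blue LEDs, 10 °C
Reagents that add atoms: none
Why: Proposed new method: photoexcited 4CzIPN and collidine oxidise the cyclopropanol O–H of 19 by proton-coupled electron transfer to the alkoxy radical, which breaks the fusion bond C1a–C6b by β-scission with release of the cyclopropane strain, so that C6b becomes the C4 ketone, the cyclopropane CH2 becomes C3 and the oxygen-stabilised radical 22 sits at C2 of the new pyranone; ArNi(II)Br from oxidative addition of 21 to Ni(0) captures 22, the Ni(III) aryl alkyl complex forms the C2–aryl bond by reductive elimination, and the reduced photocatalyst returns Ni(I) to Ni(0). The closest known reaction types are the photoredox/nickel ring-opening arylation of tertiary cyclopropanols with aryl bromides, the iron(III)-mediated ring enlargement of 1-oxy-bicyclo[n.1.0]alkanes through endocyclic scission, and the enantioselective nickel-catalysed arylation of α-oxy radicals of cyclic ethers; what is new is their union on a furan-fused cyclopropanol. No ring is closed by a new bond: the six-membered ring arises by one-carbon ring expansion of the five-membered furan ring through fragmentation of the zero-atom bridge of the 2-oxabicyclo[3.1.0]hexane unit. The new C2 centre is controlled by the chiral ligand on nickel in the radical capture and reductive elimination; the planar radical 22 has erased the ring-fusion configuration of 19, so both diastereomers converge, the ligand antipode is chosen to give 2S, and the (R) side-chain centre is not involved. The step needs endocyclic over exocyclic scission, which the ring oxygen on C1a secures (α-alkoxy secondary radical against a primary one), and it needs capture of 22 by nickel to outrun its oxidation to the chromone, hydrogen-atom transfer and addition to the side-chain alkenes, which only medium-ring cyclisations could reach.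

Step 12
Reactants: 23 (2S)-2-[2,4-bis(methoxymethoxy)phenyl]-8-lavandulyl-5-methoxy-7-(methoxymethoxy)-2,3-dihydro-4H-chromen-4-one
Product: 24 kurarinone
Conditions: HCl (1.25 M in MeOH), 25 → 40 °C, stopped at full conversion
Reagents that add atoms: none
Why: Acid-catalysed acetal methanolysis frees the three phenols without base, so C2 should not epimerise through phenoxide-driven ring opening, and the mild acid and short time are meant to keep the side-chain alkenes from being protonated or captured by the 7-OH.

**Compound list**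
1 | (S)-4-benzyl-1,3-oxazolidin-2-one | O=C1N[C@@H](Cc2ccccc2)CO1 | starting material
2 | 3-methylbut-2-enoyl chloride | CC(C)=CC(=O)Cl | starting material
3 | (S)-4-benzyl-3-(3-methylbut-2-enoyl)-1,3-oxazolidin-2-one | CC(C)=CC(=O)N1[C@@H](Cc2ccccc2)COC1=O | intermediate
4 | 1-bromo-3-methylbut-2-ene (prenyl bromide) | CC(C)=CCBr | starting material
5 | sodium (Z)-dienolate of 3 | C=C(C)/C=C(\O[Na])N1[C@@H](Cc2ccccc2)COC1=O | intermediate (not isolated)
6 | (S)-4-benzyl-3-[(2S)-5-methyl-2-(prop-1-en-2-yl)hex-4-enoyl]-1,3-oxazolidin-2-one | CC(C)=CC[C@@H](C(C)=C)C(=O)N1[C@@H](Cc2ccccc2)COC1=O | intermediate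
7 | (2S)-5-methyl-2-(prop-1-en-2-yl)hex-4-en-1-ol, (S)-lavandulol | C=C(C)[C@H](CC=C(C)C)CO | intermediate
8 | (2S)-1-iodo-5-methyl-2-(prop-1-en-2-yl)hex-4-ene, (S)-lavandulyl iodide | C=C(C)[C@H](CC=C(C)C)CI | intermediate
9 | 5-methoxybenzene-1,3-diol | COc1cc(O)cc(O)c1 | starting material
10 | 1-methoxy-3,5-bis(methoxymethoxy)benzene | COCOc1cc(OC)cc(OCOC)c1 | intermediate
11 | [4-methoxy-2,6-bis(methoxymethoxy)phenyl]lithium | [Li]c1c(OCOC)cc(OC)cc1OCOC | intermediate (not isolated)
12 | 5-methoxy-1,3-bis(methoxymethoxy)-2-[(2R)-5-methyl-2-(prop-1-en-2-yl)hex-4-en-1-yl]benzene | C=C(C)[C@H](CC=C(C)C)Cc1c(OCOC)cc(OC)cc1OCOC | intermediate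
13 | 2-chloro-N-methoxy-N-methylacetamide | CON(C)C(=O)CCl | starting material
14 | {6-methoxy-2,4-bis(methoxymethoxy)-3-[(2R)-5-methyl-2-(prop-1-en-2-yl)hex-4-en-1-yl]phenyl}lithium | C=C(C)[C@H](CC=C(C)C)Cc1c(OCOC)cc(OC)c([Li])c1OCOC | intermediate (not isolated)
15 | 2-chloro-1-{6-methoxy-2,4-bis(methoxymethoxy)-3-[(2R)-5-methyl-2-(prop-1-en-2-yl)hex-4-en-1-yl]phenyl}ethan-1-one | C=C(C)[C@H](CC=C(C)C)Cc1c(OCOC)cc(OC)c(C(=O)CCl)c1OCOC | intermediate
16 | 2-chloro-1-{2-hydroxy-6-methoxy-4-(methoxymethoxy)-3-[(2R)-5-methyl-2-(prop-1-en-2-yl)hex-4-en-1-yl]phenyl}ethan-1-one | C=C(C)[C@H](CC=C(C)C)Cc1c(OCOC)cc(OC)c(C(=O)CCl)c1O | intermediate (not isolated)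
17 | 4-methoxy-6-(methoxymethoxy)-7-[(2R)-5-methyl-2-(prop-1-en-2-yl)hex-4-en-1-yl]-1-benzofuran-3(2H)-one | C=C(C)[C@H](CC=C(C)C)Cc1c(OCOC)cc(OC)c2c1OCC2=O | intermediate
18 | lithium 4-methoxy-6-(methoxymethoxy)-7-[(2R)-5-methyl-2-(prop-1-en-2-yl)hex-4-en-1-yl]-1-benzofuran-3-olate | C=C(C)[C@H](CC=C(C)C)Cc1c(OCOC)cc(OC)c2c(O[Li])coc12 | intermediate (not isolated)
19 | 6-methoxy-4-(methoxymethoxy)-3-[(2R)-5-methyl-2-(prop-1-en-2-yl)hex-4-en-1-yl]-1,1a-dihydro-6bH-cyclopropa[b][1]benzofuran-6b-ol, cis-fused, both ring-fusion diastereomers | C=C(C)[C@H](CC=C(C)C)Cc1c(OCOC)cc(OC)c2c1OC1CC21O | intermediate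
20 | 4-bromobenzene-1,3-diol | Oc1ccc(Br)c(O)c1 | starting material
21 | 1-bromo-2,4-bis(methoxymethoxy)benzene | COCOc1ccc(Br)c(OCOC)c1 | intermediate
22 | 5-methoxy-7-(methoxymethoxy)-8-[(2R)-5-methyl-2-(prop-1-en-2-yl)hex-4-en-1-yl]-4-oxochroman-2-yl radical | C=C(C)[C@H](CC=C(C)C)Cc1c(OCOC)cc(OC)c2c1O[CH]CC2=O | intermediate (not isolated)
23 | (2S)-2-[2,4-bis(methoxymethoxy)phenyl]-5-methoxy-7-(methoxymethoxy)-8-[(2R)-5-methyl-2-(prop-1-en-2-yl)hex-4-en-1-yl]-2,3-dihydro-4H-chromen-4-one | C=C(C)[C@H](CC=C(C)C)Cc1c(OCOC)cc(OC)c2c1O[C@H](c1ccc(OCOC)cc1OCOC)CC2=O | intermediate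
24 | kurarinone, (2S)-2-(2,4-dihydroxyphenyl)-7-hydroxy-5-methoxy-8-[(2R)-5-methyl-2-(prop-1-en-2-yl)hex-4-en-1-yl]-2,3-dihydro-4H-chromen-4-one | C=C(C)[C@H](CC=C(C)C)Cc1c(O)cc(OC)c2c1O[C@H](c1ccc(O)cc1O)CC2=O | target

**Count and risks**
Total steps: 12. Longest linear sequence: 10 steps (1 → 2 → 3 → 4 → 6 → 7 → 8 → 9 → 11 → 12).

Steps most likely to fail:

1. Step 11 (proposed new method). The enantiofacial discrimination in the nickel capture of the C2 radical may be poor with the ortho-substituted aryl group. The radical may also be oxidised on to the chromone, or a two-electron nickel homoenolate pathway may cleave the exocyclic cyclopropane bond without ring expansion. The fallback uses known chemistry, sets out from 19 and 21 and returns at 23. The same ring expansion is run oxidatively (FeCl3, DMF, 0 °C), which should give 2-chloro-8-lavandulyl-5-methoxy-7-(methoxymethoxy)chroman-4-one F1; without isolation this loses HCl with NaOAc in MeOH to give 8-lavandulyl-5-methoxy-7-(methoxymethoxy)-4H-chromen-4-one F2. Bromide 21 is converted (n-BuLi, THF, −78 °C; B(Oi-Pr)3; aqueous work-up) into [2,4-bis(methoxymethoxy)phenyl]boronic acid F3. Rhodium-catalysed asymmetric 1,4-addition of F3 to F2 (Hayashi–Miyaura reaction; Rh(I) with a chiral electron-poor bisphosphine or chiral diene, toluene–H2O, no base, rt; ligand antipode chosen for 2S) should then give 23.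

2. Step 6. The basic aryllithium may remove the allylic β-hydrogen of the iodide (E2 to a conjugated diene) faster than it substitutes, and the metalation may be incompletely selective for the doubly flanked position. The fallback sets out from 7 and 10 and returns at 12. Alcohol 7 is converted with TsCl and pyridine (0 °C) into (S)-lavandulyl 4-methylbenzenesulfonate F4. Aryllithium 11, made from 10 as before, is transmetalated with MgBr2·OEt2 in THF to [4-methoxy-2,6-bis(methoxymethoxy)phenyl]magnesium bromide F5. A copper-catalysed Grignard–alkyl sulfonate cross-coupling of F5 with F4 (Li2CuCl4, 5 mol %, THF, −30 °C → rt) replaces the direct carbanion SN2 by an oxidative addition/reductive elimination at copper with a much less basic nucleophile, and should give 12.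

3. Step 9. Enolisation may be incomplete, in which case SmI2 would cleave the α-aryloxy ketone reductively, or the aromatic benzofuranolate may be too unreactive toward the samarium carbenoid. The fallback sets out from 17 and returns at 19. Ketone 17 is silylated (TMSOTf, Et3N, CH2Cl2, 0 °C) to 7-lavandulyl-4-methoxy-6-(methoxymethoxy)-3-(trimethylsilyloxy)-1-benzofuran F6. A Simmons–Smith cyclopropanation with a limited amount of Et2Zn/CH2I2 (CH2Cl2, −20 °C) should take the doubly oxygenated C2=C3 bond ahead of the isolated alkenes and give the 6b-trimethylsilyloxy cyclopropa[b]benzofuran F7. Methanolysis of the silyl ether (K2CO3, MeOH, 0 °C) should then give 19.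

**Further compounds**
F1 | step 11 | 2-chloro-5-methoxy-7-(methoxymethoxy)-8-[(2R)-5-methyl-2-(prop-1-en-2-yl)hex-4-en-1-yl]chroman-4-one (not isolated) | C=C(C)[C@H](CC=C(C)C)Cc1c(OCOC)cc(OC)c2c1OC(Cl)CC2=O
F2 | step 11 | 5-methoxy-7-(methoxymethoxy)-8-[(2R)-5-methyl-2-(prop-1-en-2-yl)hex-4-en-1-yl]-4H-chromen-4-one | C=C(C)[C@H](CC=C(C)C)Cc1c(OCOC)cc(OC)c2c1occc2=O
F3 | step 11 | [2,4-bis(methoxymethoxy)phenyl]boronic acid | COCOc1ccc(B(O)O)c(OCOC)c1
F4 | step 6 | (2S)-5-methyl-2-(prop-1-en-2-yl)hex-4-en-1-yl 4-methylbenzenesulfonate | C=C(C)[C@H](CC=C(C)C)COS(=O)(=O)c1ccc(C)cc1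
F5 | step 6 | [4-methoxy-2,6-bis(methoxymethoxy)phenyl]magnesium bromide | Br[Mg]c1c(OCOC)cc(OC)cc1OCOC
F6 | step 9 | 4-methoxy-6-(methoxymethoxy)-7-[(2R)-5-methyl-2-(prop-1-en-2-yl)hex-4-en-1-yl]-3-(trimethylsilyloxy)-1-benzofuran | C=C(C)[C@H](CC=C(C)C)Cc1c(OCOC)cc(OC)c2c(O[Si](C)(C)C)coc12
F7 | step 9 | 6-methoxy-4-(methoxymethoxy)-3-[(2R)-5-methyl-2-(prop-1-en-2-yl)hex-4-en-1-yl]-6b-(trimethylsilyloxy)-1,1a-dihydro-6bH-cyclopropa[b][1]benzofuran, cis-fused, both ring-fusion diastereomers | C=C(C)[C@H](CC=C(C)C)Cc1c(OCOC)cc(OC)c2c1OC1CC21O[Si](C)(C)C
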